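**Plan**
- Feature: in the pyran ring, O2'–C3'(acyl)=C4' is the enol of a δ-lactone whose former carbonyl carbon C3' carries the isovaleryl carbonyl. C3'–C(acyl) and C(acyl)–CH2 are therefore cut together, leaving a lactone enol phosphate, CO and an isobutylzinc reagent.
- Order of cuts: first C2–OAc and C3=O of the benzofuranone ring (back to a 3-acetoxybenzofuran), then the two acyl bonds, then O2'–C3' (lactone) and C1'–H (ketone). Last comes C2–C1' (2-lithiobenzofuran plus nepetalactone, whose C1 becomes C1' and whose C3 becomes the new lactone carbonyl C3').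
- Forward: the furan ring of the benzofuran is closed first and the cyclopentane is bought ready-made. The pyran ring is opened in the fragment union and closed again as the transposed lactone, the side chain is joined in the key step, and C2 is oxidised last.
- Stereochemistry: C4a', C7' and C7a' come from nepetalactone. C1' comes from an oxazaborolidine-controlled ketone reduction. C2 comes from an epoxidation steered by C1' followed by anti acetoxy migration. C4' is never a lasting stereocentre.

Key step: step 10

Assumption: (4aS,7S,7aR)-nepetalactone is taken as a purchasable single isomer (main constituent of commercial catnip oil). Unprimed locants are those of the benzofuran(one) (O1, C2, C3, C3a, C4 to C7, C7a), primed ones those of the cyclopenta[c]pyran (C1', O2', C3', C4', C4a', C5' to C7', C7a'), and both sets are kept for open-chain intermediates.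

Step 1
Reactants: 1 1-(2-hydroxy-6-methylphenyl)ethanone
Product: 2 2-bromo-1-(2-hydroxy-6-methylphenyl)ethanone
Conditions: CuBr2, EtOAc/CHCl3, reflux
Reagents that add atoms: copper dibromide, Br[Cu]Br
Why: Heterogeneous α-bromination of an aryl methyl ketone with CuBr2 goes through the copper-bound enol, stops at the monobromide and, since no free bromine builds up, leaves the hydrogen-bonded phenol ring alone.

Step 2
Reactants: 2 2-bromo-1-(2-hydroxy-6-methylphenyl)ethanone
Product: 3 4-methylbenzofuran-3(2H)-one
Conditions: NaOAc, EtOH, reflux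
Reagents that add atoms: none
Why: Intramolecular Williamson etherification (5-exo-tet attack of the phenol oxygen on the CH2Br carbon) is the standard closure of benzofuran-3(2H)-ones, and the weak base NaOAc avoids self-condensation of the product.

Step 3
Reactants: 3 4-methylbenzofuran-3(2H)-one
Product: 4 4-methyl-3-(triisopropylsilyloxy)benzofuran
Conditions: i-Pr3SiOTf, Et3N, CH2Cl2, 0 °C
Reagents that add atoms: triisopropylsilyl trifluoromethanesulfonate, CC(C)[Si](OS(=O)(=O)C(F)(F)F)(C(C)C)C(C)C
Why: Soft enolisation and O-silylation (silyl enol ether formation) is driven by aromatisation to the benzofuran, and the bulky Si(i-Pr)3 group is chosen because it must later survive an organolithium, KN(SiMe3)2 and an organozinc.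

Step 4
Reactants: 4 4-methyl-3-(triisopropylsilyloxy)benzofuran; 5 (4aS,7S,7aR)-nepetalactone
Product: 8 2-{(1R,2R,3S)-3-methyl-2-[4-methyl-3-(triisopropylsilyloxy)benzofuran-2-carbonyl]cyclopentyl}propanal (keto aldehyde; both epimers at the formyl-bearing carbon C4'), via 2-lithiobenzofuran 6 (not isolated), via lithium enolate 7 (not isolated)
Conditions: n-BuLi, THF, −78 °C; cannulated into 5, THF, −78 °C (inverse addition); AcOH, −78 °C
Reagents that add atoms: none
Why: α-Lithiation of the benzofuran at C2 (its most acidic C–H, flanked by O1 and the silyloxy group, with the bulk of Si(i-Pr)3 holding back O-to-C silyl migration at −78 °C) is followed by acyl substitution on the enol lactone, the first stage of a Fujimoto–Belleau type opening, which expels the C3' enolate and forms C2–C1' without touching C4a', C7' or C7a'; over-addition is checked by inverse addition and by the push–pull deactivation of the new ketone, and the epimer mixture at C4' is harmless because that carbon becomes trigonal in step 8.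

Step 5
Reactants: 8 keto aldehyde
Product: 9 2-{(1S,2R,3S)-3-methyl-2-[4-methyl-3-(triisopropylsilyloxy)benzofuran-2-carbonyl]cyclopentyl}propanoic acid (keto acid; both C4' epimers)
Conditions: NaClO2, NaH2PO4, 2-methyl-2-butene, t-BuOH/H2O, 0 °C to rt
Reagents that add atoms: sodium chlorite, [Na+].[O-]Cl=O
Why: Pinnick oxidation takes the α-branched aldehyde to the acid under buffered conditions that do not enolise the C1' ketone (so C7a' is safe), and it is placed here because the 2-acyl group still deactivates the silyloxybenzofuran towards the chlorine oxidants, which 2-methyl-2-butene scavenges as well.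

Step 6
Reactants: 9 keto acid
Product: 10 methyl 2-{(1S,2R,3S)-3-methyl-2-[4-methyl-3-(triisopropylsilyloxy)benzofuran-2-carbonyl]cyclopentyl}propanoate (keto ester; both C4' epimers)
Conditions: Me3SiCHN2, toluene/MeOH, 0 °C
Reagents that add atoms: trimethylsilyldiazomethane, C[Si](C)(C)C=[N+]=[N-]
Why: Methyl ester formation with trimethylsilyldiazomethane is neutral and fast, and it removes the acidic proton and the borane-reducible carboxyl group that a free acid would offer to the reagent of the next step.

Step 7
Reactants: 10 keto ester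
Product: 12 (1R,4aS,7S,7aR)-4,7-dimethyl-1-[4-methyl-3-(triisopropylsilyloxy)benzofuran-2-yl]hexahydrocyclopenta[c]pyran-3(1H)-one (δ-lactone; both C4' epimers), via hydroxy ester 11 (not isolated)
Conditions: 2-methyl-CBS-oxazaborolidine [1-methyl-3,3-diphenyltetrahydro-1H,3H-pyrrolo[1,2-c][1,3,2]oxazaborole] as whichever enantiomer delivers the (1'R)-alcohol, BH3·SMe2, THF, −20 °C; MeOH; then pyridinium p-toluenesulfonate (cat.), toluene, 60 °C
Reagents that add atoms: none
Why: Corey–Bakshi–Shibata reduction followed by acid-catalysed lactonisation of the δ-hydroxy ester: the ketone binds to the oxazaborolidine·BH3 complex with the extended silyloxybenzofuranyl group as the large substituent turned away from the catalyst, whose enantiomer is chosen so that hydride reaches the Si face of C1' and sets (1'R); ester and silyl ether are inert to BH3·SMe2 at this temperature, and the cis relation of the two side arms on the cyclopentane lets a very mild acid close the ring with the aryl group on the convex face.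

Step 8
Reactants: 12 δ-lactone
Product: 14 (1R,4aS,7S,7aR)-4,7-dimethyl-1-[4-methyl-3-(triisopropylsilyloxy)benzofuran-2-yl]-1,4a,5,6,7,7a-hexahydrocyclopenta[c]pyran-3-yl diphenyl phosphate (ketene acetal phosphate), via potassium enolate 13 (not isolated)
Conditions: KN(SiMe3)2, (PhO)2P(O)Cl, DMPU, THF, −78 °C; chromatography on Et3N-treated silica
Reagents that add atoms: diphenyl chlorophosphate, O=P(Cl)(Oc1ccccc1)Oc1ccccc1
Why: Lactone to ketene acetal phosphate conversion: KN(SiMe3)2 removes the only α-hydrogen of the lactone (at C4'), the hard phosphoryl chloride traps the potassium enolate on oxygen (aided by DMPU), and because C4' becomes trigonal both C4' epimers of 12 merge into one compound while C1', C4a', C7' and C7a' are untouched.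

Step 9
Reactants: 15 1-bromo-2-methylpropane
Product: 16 isobutylzinc bromide (THF solution containing LiCl)
Conditions: Zn dust (activated with BrCH2CH2Br and Me3SiCl, cat.), LiCl, THF, 50 °C
Reagents that add atoms: zinc, [Zn]
Why: Direct insertion of activated zinc into a primary alkyl bromide, accelerated by LiCl, is a standard preparation of alkylzinc halides and gives a titratable solution.

Step 10
Reactants: 14 ketene acetal phosphate; 16 isobutylzinc bromide; 17 carbon monoxide
Product: 18 1-{(1R,4aS,7S,7aR)-4,7-dimethyl-1-[4-methyl-3-(triisopropylsilyloxy)benzofuran-2-yl]-1,4a,5,6,7,7a-hexahydrocyclopenta[c]pyran-3-yl}-3-methylbutan-1-one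
Conditions: Pd(PPh3)4 (10 mol %), LiCl, CO (3 bar), THF, 50 °C, 16 added slowly by pump
Reagents that add atoms: carbon monoxide 17, [C-]#[O+]; isobutylzinc bromide 16, CC(C)C[Zn]Br
Why: Zerovalent palladium inserts into the C3'–O(phosphate) bond of 14, migratory insertion of CO turns the alkenylpalladium species into an α-alkoxyacryloylpalladium species, and transmetalation from 16 followed by reductive elimination releases 18, so that C3'–C(acyl) and C(acyl)–CH2 are made in one catalytic cycle. The closest known reactions are the Pd(PPh3)4-catalysed Negishi coupling and alkoxycarbonylation of lactone-derived ketene acetal phosphates, the carbonylative Suzuki coupling of lactone enol triflates, and the carbonylative Negishi ketone synthesis from alkenyl or aryl electrophiles, CO and alkylzinc halides. No ring is closed and no stereocentre is created; C4' is already trigonal in 14, and C1', C4a', C7' and C7a' are spectators. The selectivity needed is CO uptake before alkyl transfer: it is secured by CO pressure, by keeping 16 scarce through slow addition, and by the substrate itself, since the alkenylpalladium centre flanked by O2' and the C4' methyl group is too crowded for fast direct transmetalation whereas insertion of the small CO moves the metal one atom outwards. Reductive elimination from the acyl(isobutyl)palladium species should outrun β-hydride elimination, the alkylzinc halide does not add to the ketone formed, LiCl helps the phosphate to leave, and the silyl ether and the benzofuran are inert.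

Step 11
Reactants: 18 silyl-protected ketone
Product: 20 2-[(1R,4aS,7S,7aR)-4,7-dimethyl-3-(3-methylbutanoyl)-1,4a,5,6,7,7a-hexahydrocyclopenta[c]pyran-1-yl]-4-methylbenzofuran-3-yl acetate, via ammonium benzofuranolate 19 (not isolated)
Conditions: Ac2O (excess), Bu4NF, THF, −78 to 0 °C
Reagents that add atoms: acetic anhydride, CC(=O)OC(C)=O
Why: Fluoride-promoted O-acylation of a silyl enol ether: fluoride cleaves the O–Si bond and the benzofuran-3-olate 19 is acetylated on oxygen at once by the acylating agent already present, which keeps the benzofuran aromatic, while the low temperature and the in situ trap leave the olate no time for retro-oxa-Michael expulsion of O2' from C1'.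

Step 12
Reactants: 20 3-acetoxybenzofuran
Product: 22 (2R)-2-[(1R,4aS,7S,7aR)-4,7-dimethyl-3-(3-methylbutanoyl)-1,4a,5,6,7,7a-hexahydrocyclopenta[c]pyran-1-yl]-4-methyl-3-oxo-2,3-dihydrobenzofuran-2-yl acetate (target), via benzofuran epoxide 21 (not isolated)
Conditions: dimethyldioxirane (acetone solution, 1 equiv), CH2Cl2, −40 °C to rt
Reagents that add atoms: dimethyldioxirane, CC1(C)OO1
Why: Enol ester epoxidation followed by the enol ester epoxide to α-acyloxy ketone rearrangement: the electrophilic oxidant should prefer the doubly oxygenated C2=C3 bond to C3'=C4', which the isovaleryl carbonyl deactivates; A(1,3) strain against the 3-acetoxy group holds H1' in the benzofuran plane so that O2' and C7a' flank the two faces and oxygen arrives from the O2' side, away from C7a' and the C7' methyl group; the labile 2-alkoxy epoxide 21 then opens at C2 while the acetoxy group, lying on the opposite face, bridges from C3 to C2 through a five-membered acetoxonium ion and ends on C2 anti to the former epoxide oxygen, which sets (2R) and frees the C3 ketone.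

**Compound list**
1 | 1-(2-hydroxy-6-methylphenyl)ethanone | CC(=O)c1c(C)cccc1O | starting material
2 | 2-bromo-1-(2-hydroxy-6-methylphenyl)ethanone | O=C(CBr)c1c(C)cccc1O | intermediate
3 | 4-methylbenzofuran-3(2H)-one | O=C1COc2cccc(C)c12 | intermediate
4 | 4-methyl-3-(triisopropylsilyloxy)benzofuran | CC(C)[Si](C(C)C)(C(C)C)Oc1coc2cccc(C)c12 | intermediate
5 | (4aS,7S,7aR)-nepetalactone, (4aS,7S,7aR)-4,7-dimethyl-5,6,7,7a-tetrahydrocyclopenta[c]pyran-1(4aH)-one | O=C1OC=C(C)[C@H]2CC[C@H](C)[C@H]21 | starting material
6 | 2-lithio-4-methyl-3-(triisopropylsilyloxy)benzofuran | CC(C)[Si](C(C)C)(C(C)C)Oc1c([Li])oc2cccc(C)c12 | intermediate (not isolated)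
7 | lithium enolate of keto aldehyde 8 (enolate oxygen cis to C4a') | [Li]O/C=C(/C)[C@H]1CC[C@H](C)[C@H]1C(=O)c1oc2cccc(C)c2c1O[Si](C(C)C)(C(C)C)C(C)C | intermediate (not isolated)
8 | 2-{(1R,2R,3S)-3-methyl-2-[4-methyl-3-(triisopropylsilyloxy)benzofuran-2-carbonyl]cyclopentyl}propanal, both C4' epimers | O=CC(C)[C@H]1CC[C@H](C)[C@H]1C(=O)c1oc2cccc(C)c2c1O[Si](C(C)C)(C(C)C)C(C)C | intermediate
9 | 2-{(1S,2R,3S)-3-methyl-2-[4-methyl-3-(triisopropylsilyloxy)benzofuran-2-carbonyl]cyclopentyl}propanoic acid, both C4' epimers | OC(=O)C(C)[C@H]1CC[C@H](C)[C@H]1C(=O)c1oc2cccc(C)c2c1O[Si](C(C)C)(C(C)C)C(C)C | intermediate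
10 | methyl ester of 9, both C4' epimers | COC(=O)C(C)[C@H]1CC[C@H](C)[C@H]1C(=O)c1oc2cccc(C)c2c1O[Si](C(C)C)(C(C)C)C(C)C | intermediate
11 | methyl 2-{(1S,2R,3S)-2-[(R)-hydroxy(4-methyl-3-(triisopropylsilyloxy)benzofuran-2-yl)methyl]-3-methylcyclopentyl}propanoate, both C4' epimers | COC(=O)C(C)[C@H]1CC[C@H](C)[C@H]1[C@@H](O)c1oc2cccc(C)c2c1O[Si](C(C)C)(C(C)C)C(C)C | intermediate (not isolated)
12 | (1R,4aS,7S,7aR)-4,7-dimethyl-1-[4-methyl-3-(triisopropylsilyloxy)benzofuran-2-yl]hexahydrocyclopenta[c]pyran-3(1H)-one, both C4' epimers | CC(C)[Si](C(C)C)(C(C)C)Oc1c([C@@H]2OC(=O)C(C)[C@H]3CC[C@H](C)[C@H]32)oc2cccc(C)c12 | intermediate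
13 | potassium enolate of 12 | CC(C)[Si](C(C)C)(C(C)C)Oc1c([C@@H]2OC(O[K])=C(C)[C@H]3CC[C@H](C)[C@H]32)oc2cccc(C)c12 | intermediate (not isolated)
14 | (1R,4aS,7S,7aR)-4,7-dimethyl-1-[4-methyl-3-(triisopropylsilyloxy)benzofuran-2-yl]-1,4a,5,6,7,7a-hexahydrocyclopenta[c]pyran-3-yl diphenyl phosphate | CC(C)[Si](C(C)C)(C(C)C)Oc1c([C@@H]2OC(OP(=O)(Oc4ccccc4)Oc4ccccc4)=C(C)[C@H]3CC[C@H](C)[C@H]32)oc2cccc(C)c12 | intermediate
15 | 1-bromo-2-methylpropane | CC(C)CBr | starting material
16 | isobutylzinc bromide | CC(C)C[Zn]Br | intermediate
17 | carbon monoxide | [C-]#[O+] | starting material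
18 | 1-{(1R,4aS,7S,7aR)-4,7-dimethyl-1-[4-methyl-3-(triisopropylsilyloxy)benzofuran-2-yl]-1,4a,5,6,7,7a-hexahydrocyclopenta[c]pyran-3-yl}-3-methylbutan-1-one | CC(C)[Si](C(C)C)(C(C)C)Oc1c([C@@H]2OC(C(=O)CC(C)C)=C(C)[C@H]3CC[C@H](C)[C@H]32)oc2cccc(C)c12 | intermediate
19 | tetrabutylammonium benzofuran-3-olate derived from 18 | CCCC[N+](CCCC)(CCCC)CCCC.[O-]c1c([C@@H]2OC(C(=O)CC(C)C)=C(C)[C@H]3CC[C@H](C)[C@H]32)oc2cccc(C)c12 | intermediate (not isolated)
20 | 2-[(1R,4aS,7S,7aR)-4,7-dimethyl-3-(3-methylbutanoyl)-1,4a,5,6,7,7a-hexahydrocyclopenta[c]pyran-1-yl]-4-methylbenzofuran-3-yl acetate | CC(=O)Oc1c([C@@H]2OC(C(=O)CC(C)C)=C(C)[C@H]3CC[C@H](C)[C@H]32)oc2cccc(C)c12 | intermediate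
21 | (2S,3R)-2,3-epoxide of 20, oxirane oxygen on the benzofuran face next to O2' | CC(=O)O[C@@]12O[C@]1([C@@H]3OC(C(=O)CC(C)C)=C(C)[C@H]4CC[C@H](C)[C@H]43)Oc1cccc(C)c12 | intermediate (not isolated)
22 | (2R)-2-[(1R,4aS,7S,7aR)-4,7-dimethyl-3-(3-methylbutanoyl)-1,4a,5,6,7,7a-hexahydrocyclopenta[c]pyran-1-yl]-4-methyl-3-oxo-2,3-dihydrobenzofuran-2-yl acetate | CC(=O)O[C@@]1([C@@H]2OC(C(=O)CC(C)C)=C(C)[C@H]3CC[C@H](C)[C@H]32)Oc2cccc(C)c2C1=O | target

Total step count: 12. Longest linear sequence: 11 (steps 1 to 8 and 10 to 12); step 9 is a one-step side branch.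

**Steps most likely to fail**

Step 10. Insertion of zerovalent palladium into the C3'–O bond of a tetrasubstituted ketene acetal phosphate may be slowed further by CO. Hydrolysis of the phosphate back to the lactone, direct isobutyl transfer without CO uptake, or reduction by β-hydride transfer could then take over. The fallback splits the three-component union into separate carbonylation and alkylation events, each known on its substrate class. Setting out from 14, Pd(PPh3)4, CO, MeOH and Et3N in DMF should give the methyl 3'-carboxylate F1. MeNH(OMe)·HCl with i-PrMgCl in THF converts it into the N-methoxy-N-methylamide F2. i-BuMgBr in THF at 0 °C then delivers ketone 18, where the route is rejoined.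

Step 12. Three processes threaten this step:
- oxidation at C3'=C4' in place of C2=C3;
- oxygen transfer to the face next to C7a';
- valence isomerisation of the epoxide to an ortho-quinone methide, with drift of the acetyl group to the phenol oxygen.

Step 7. Facial selectivity may be poor, because both flanks of the ketone are bulky and the resident stereocentres at C7a' and C4a' may oppose the catalyst. The fallback gives up reagent control and makes the sequence stereoconvergent. Setting out from keto acid 9 (step 6 is skipped), NaBH4 in THF/MeOH reduces the ketone of the carboxylate to the (1'R)-hydroxy acid F3 and the (1'S)-hydroxy acid F4, which are separated. F3 is closed with retention by EDC·HCl and DMAP in CH2Cl2. F4 is closed with inversion at C1' by Mitsunobu lactonisation (PPh3, DIAD, toluene, high dilution). Both come back to the route at 12.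

**Further compounds**
F1 | step 10 | methyl (1R,4aS,7S,7aR)-4,7-dimethyl-1-[4-methyl-3-(triisopropylsilyloxy)benzofuran-2-yl]-1,4a,5,6,7,7a-hexahydrocyclopenta[c]pyran-3-carboxylate | CC(C)[Si](C(C)C)(C(C)C)Oc1c([C@@H]2OC(C(=O)OC)=C(C)[C@H]3CC[C@H](C)[C@H]32)oc2cccc(C)c12
F2 | step 10 | corresponding N-methoxy-N-methyl-3-carboxamide | CC(C)[Si](C(C)C)(C(C)C)Oc1c([C@@H]2OC(C(=O)N(C)OC)=C(C)[C@H]3CC[C@H](C)[C@H]32)oc2cccc(C)c12
F3 | step 7 | (1'R)-hydroxy acid, 2-{(1S,2R,3S)-2-[(R)-hydroxy(4-methyl-3-(triisopropylsilyloxy)benzofuran-2-yl)methyl]-3-methylcyclopentyl}propanoic acid, both C4' epimers | OC(=O)C(C)[C@H]1CC[C@H](C)[C@H]1[C@@H](O)c1oc2cccc(C)c2c1O[Si](C(C)C)(C(C)C)C(C)C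
F4 | step 7 | (1'S)-hydroxy acid, C1' epimer of F3 | OC(=O)C(C)[C@H]1CC[C@H](C)[C@H]1[C@H](O)c1oc2cccc(C)c2c1O[Si](C(C)C)(C(C)C)C(C)C
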